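**Retrosynthetic overview**
1. Target 45 ⇐ ten-membered C9 ketone 36 carrying the C5=C16 methylene; the endgame is C9 reduction, C7 lactone, C11 epoxide from the ketone, C6 OH→Cl with inversion, and acetates.
2. 36 ⇐ tricycle 35 by Grob fragmentation. In the ring C1–C10 the methylene carbon C5 and the oxygenated C9 face each other, so a transannular C5–C9 bond (cyclopentane ring C, C5–C9, fused to cycloheptane ring B, C1–C5/C9/C10) plus a C16 mesylate is a 1,3-diol monosulfonate.
3. 35 ⇐ cyclopentene 33, with C6, C7 and C8 set on the rigid cis-fused rings B/C ⇐ tricyclic ketol 21 by samarium Reformatsky closure of ring B (C9–C10).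
4. 21 ⇐ Michael union (C4–C5) of keto ester 11 (ring C) with ring A vinyl ketone 10, made from 2-methylcyclohexane-1,3-dione by yeast desymmetrisation.
5. Ring order: A, then C (joined), then B (closed), then the ten-membered ring by scission, then lactone and epoxide.

Key step: step 28

Remarks: briarane numbering is used throughout (C1 quaternary methyl carbon, C10 ring-fusion CH, C11 epoxide carbon, C14 cyclohexane CHOAc, C16 exocyclic methylene, C17/C19 lactone CHMe/C=O). The sense of induction in step 9 is assumed to follow the cinchona catalyst; the pseudo-enantiomeric catalyst is used if the other C5 epimer forms. C2 in 9 is an epimer mixture erased in step 8. C17 is carried as an epimer mixture from step 23 and set in step 34. C10/C11 of 19 and 20 are drawn as one trans isomer and are reset in step 17.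

**Step 1**
Reactants: 1 2-methylcyclohexane-1,3-dione; 2 allyl bromide
Product: 3 2-allyl-2-methylcyclohexane-1,3-dione
Conditions: NaOH (1 M aq.), rt
Reagents that add atoms: none
Why: C-alkylation of the stabilised 1,3-dione enolate with an allylic halide gives the quaternary, still achiral dione.

**Step 2**
Reactants: 3 2-allyl-2-methylcyclohexane-1,3-dione
Product: 4 (2S,3S)-2-allyl-3-hydroxy-2-methylcyclohexan-1-one
Conditions: baker's yeast, sucrose, H2O, 30 °C
Reagents that add atoms: none
Why: Enzymatic desymmetrising reduction of one enantiotopic carbonyl sets C1 and C14 together, hydride adding anti to the allyl group so that the 14-OH is cis to the allyl arm.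

**Step 3**
Reactants: 4 (2S,3S)-2-allyl-3-hydroxy-2-methylcyclohexan-1-one
Product: 5 C14 triethylsilyl ether of 4
Conditions: TESCl, imidazole, DMF, rt
Reagents that add atoms: chlorotriethylsilane, CC[Si](Cl)(CC)CC
Why: Silylation of the secondary alcohol masks it for the strong base of step 5 and keeps it from adding to the enone of step 8.

**Step 4**
Reactants: 5 C14 triethylsilyl ether of 4
Product: 6 (E)-prop-1-enyl ketone
Conditions: RuHCl(CO)(PPh3)3 (5 mol %), toluene, 80 °C
Reagents that add atoms: none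
Why: Ruthenium hydride-catalysed alkene isomerisation moves the terminal double bond to the more stable (E)-propenyl position next to C1.

**Step 5**
Reactants: 6 (E)-prop-1-enyl ketone
Product: 7 C10 enol triflate
Conditions: KHMDS, PhNTf2, THF, −78 °C
Reagents that add atoms: N-phenylbis(trifluoromethanesulfonimide), O=S(=O)(N(c1ccccc1)S(=O)(=O)C(F)(F)F)C(F)(F)F
Why: The ketone can enolise only toward C11 because C1 is quaternary, and O-triflation of the enolate masks C10 and prepares the C10=C11 alkene.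

**Step 6**
Reactants: 7 C10 enol triflate
Product: 8 ring A aldehyde (C2 formyl on C1)
Conditions: OsO4 (2 mol %), NaIO4, 2,6-lutidine, dioxane/H2O, rt
Reagents that add atoms: osmium tetroxide, O=[Os](=O)(=O)=O; sodium periodate, [Na+].[O-]I(=O)(=O)=O
Why: Lemieux–Johnson cleavage attacks the electron-rich propenyl alkene and not the electron-poor enol triflate, leaving the non-enolisable C2 aldehyde.

**Step 7**
Reactants: 8 ring A aldehyde
Product: 9 C2 vinyl carbinol (both C2 epimers)
Conditions: CH2=CHMgBr, THF, −78 °C; NH4Cl (aq.)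
Reagents that add atoms: vinylmagnesium bromide, C=C[Mg]Br
Why: Grignard 1,2-addition to the aldehyde brings in C3 and C4, and the uncontrolled C2 configuration is erased in step 8.

**Step 8**
Reactants: 9 C2 vinyl carbinol
Product: 10 ring A vinyl ketone
Conditions: Dess–Martin periodinane, NaHCO3, CH2Cl2, 0 °C
Reagents that add atoms: none
Why: Oxidation of the allylic alcohol gives the vinyl ketone acceptor for the Michael union.

**Step 9**
Reactants: 10 ring A vinyl ketone; 11 methyl 2-oxocyclopentane-1-carboxylate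
Product: 12 Michael adduct with quaternary C5
Conditions: 9-O-(9-phenanthryl)cupreine (10 mol %), CH2Cl2, −24 °C
Reagents that add atoms: none
Why: Bifunctional cinchona-catalysed Michael addition of the cyclic β-keto ester forms C4–C5 and sets the quaternary C5 under catalyst control, the ring A stereocentres being five bonds away.

**Step 10**
Reactants: 12 Michael adduct
Product: 13 C14 alcohol
Conditions: HF·pyridine, pyridine, THF, 0 °C
Reagents that add atoms: none
Why: Fluoride-mediated desilylation frees the C14 hydroxyl, now safe because the enone is consumed, to direct the next reduction.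

**Step 11**
Reactants: 13 C14 alcohol
Product: 14 anti-1,3-diol (2S,14S)
Conditions: Me4NBH(OAc)3, MeCN/AcOH, −20 °C
Reagents that add atoms: none
Why: Evans–Saksena reduction: the C14 hydroxyl binds the borohydride and delivers hydride through a chair transition state, giving the 1,3-anti diol at C2 and leaving the undirected cyclopentanone untouched.

**Step 12**
Reactants: 14 anti-1,3-diol
Product: 15 bis(triethylsilyl) ether
Conditions: TESCl, imidazole, DMAP, DMF, 40 °C
Reagents that add atoms: chlorotriethylsilane, CC[Si](Cl)(CC)CC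
Why: Silylation protects both hindered secondary alcohols as acid-labile ethers without silylating the ketone.

**Step 13**
Reactants: 15 bis(triethylsilyl) ether
Product: 16 cyclohexene keto ester (C10=C11)
Conditions: Pd(OAc)2 (5 mol %), PPh3, HCO2H, Bu3N, DMF, 60 °C
Reagents that add atoms: none
Why: Palladium-catalysed formate reduction of the enol triflate (oxidative addition, hydride transfer, reductive elimination) gives the C10=C11 alkene.

**Step 14**
Reactants: 16 cyclohexene keto ester
Product: 18 ring C cyclopentenone (C9 ketone and C7=C8), via silyl enol ether 17 (not isolated)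
Conditions: LiHMDS, TMSCl, THF, −78 °C; then Pd(OAc)2, MeCN, rt
Reagents that add atoms: none
Why: Saegusa–Ito dehydrogenation: the ketone enolises only toward C8, and the palladium enolate undergoes β-hydride elimination to the enone.

**Step 15**
Reactants: 18 ring C cyclopentenone
Product: 19 trans-bromohydrin (C10 Br and C11 OH)
Conditions: NBS, acetone/H2O, 0 °C
Reagents that add atoms: N-bromosuccinimide, O=C1CCC(=O)N1Br; water, O
Why: Bromohydrin formation on the only electron-rich alkene, water opening the bromonium ion trans at C11, the carbon remote from the quaternary C1.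

**Step 16**
Reactants: 19 trans-bromohydrin
Product: 20 α-bromo ketone (C10 Br and C11 ketone)
Conditions: Dess–Martin periodinane, NaHCO3, CH2Cl2, rt
Reagents that add atoms: none
Why: Oxidation of the secondary alcohol gives the α-bromo ketone that fixes the C10 enolate regiochemistry.

**Step 17**
Reactants: 20 α-bromo ketone
Product: 21 tricyclic ketol (C9 OH and C11 ketone)
Conditions: SmI2 (2.2 equiv), THF, −78 °C
Reagents that add atoms: none
Why: Samarium Reformatsky-type aldol: reduction of the C–Br bond gives the C10 samarium enolate, which adds to the C9 carbonyl on the face carrying the C4 tether so that rings B and C are cis-fused with 9-OH cis to the ester, while C10, α to the ketone, settles with H10 trans to the C1 methyl (diequatorial on ring A).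

**Step 18**
Reactants: 21 tricyclic ketol
Product: 23 C11 dioxolane C9 trimethylsilyl ether, via silyl ether ketone 22 (not isolated)
Conditions: TMSOTf, 2,6-lutidine, CH2Cl2, −78 °C; then (TMSOCH2)2, TMSOTf (cat.), −78 to −20 °C
Reagents that add atoms: trimethylsilyl trifluoromethanesulfonate, C[Si](C)(C)OS(=O)(=O)C(F)(F)F; 1,2-bis(trimethylsilyloxy)ethane, C[Si](C)(C)OCCO[Si](C)(C)C
Why: O-silylation of the tertiary alcohol and silyl triflate-catalysed ketalisation protect C11 under aprotic conditions that avoid retro-aldol cleavage and dehydration of the ketol.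

**Step 19**
Reactants: 23 C11 dioxolane C9 trimethylsilyl ether
Product: 24 C16 primary alcohol
Conditions: LiAlH4, Et2O, 0 °C
Reagents that add atoms: none
Why: Hydride reduction of the neopentyl ester gives the C16 alcohol while ketal and silyl ethers are inert.

**Step 20**
Reactants: 24 C16 primary alcohol
Product: 25 C16 mesylate
Conditions: MsCl, Et3N, CH2Cl2, 0 °C
Reagents that add atoms: methanesulfonyl chloride, CS(=O)(=O)Cl
Why: Sulfonylation of the only free hydroxyl installs the nucleofuge early, a neopentyl mesylate being inert to the neutral and acidic steps that follow and unable to fragment while the C9 oxygen is silylated or protonated.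

**Step 21**
Reactants: 25 C16 mesylate
Product: 26 C6 enone (C6 ketone and C7=C8)
Conditions: CrO3, 3,5-dimethylpyrazole, CH2Cl2, −20 °C
Reagents that add atoms: chromium trioxide, O=[Cr](=O)=O
Why: Allylic oxidation at C6, the only allylic methylene since C9 is quaternary, gives the cyclopentenone that carries the C6 oxygen.

**Step 22**
Reactants: 27 methyl propanoate
Product: 28 (E)-1-methoxy-1-(trimethylsilyloxy)prop-1-ene
Conditions: LDA, THF, −78 °C; then TMSCl
Reagents that add atoms: chlorotrimethylsilane, C[Si](C)(C)Cl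
Why: Kinetic ester enolisation and O-silylation give the silyl ketene acetal.

**Step 23**
Reactants: 26 C6 enone; 28 (E)-1-methoxy-1-(trimethylsilyloxy)prop-1-ene
Product: 30 C8-substituted enone (C17 epimers), via silyl enol ether 29 (not isolated)
Conditions: LiClO4 (cat.), CH2Cl2, rt; then Pd(OAc)2, MeCN, rt
Reagents that add atoms: none
Why: Mukaiyama–Michael addition attaches C17 to C8 and Saegusa–Ito oxidation of the silyl enol ether restores the enone with C8 substituted, C17 forming as an epimer mixture because it is acidic at this stage.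

**Step 24**
Reactants: 30 C8-substituted enone
Product: 32 C6,C9 diol (6-OH trans to 9-OH), via hydroxy enone 31 (not isolated)
Conditions: PPTS, MeOH, 0 °C; then Me4NBH(OAc)3, MeCN/AcOH, −20 °C
Reagents that add atoms: none
Why: After methanolysis of the silyl ether, Evans–Saksena 1,2-reduction delivers hydride from the 9-OH across the convex face, so the 6-OH ends on the concave face, trans to 9-OH.

**Step 25**
Reactants: 32 C6,C9 diol
Product: 33 C6 triisopropylsilyl ether
Conditions: TIPSOTf, 2,6-lutidine, CH2Cl2, −40 °C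
Reagents that add atoms: triisopropylsilyl trifluoromethanesulfonate, CC(C)[Si](OS(=O)(=O)C(F)(F)F)(C(C)C)C(C)C
Why: The secondary allylic alcohol is silylated in preference to the tertiary one under a non-deprotonating base, which blocks the C6 oxygen from acting as an alkoxide toward the mesylate.

**Step 26**
Reactants: 33 C6 triisopropylsilyl ether
Product: 34 C7,C8,C9 all-cis triol
Conditions: OsO4, TMEDA, CH2Cl2, −78 °C; then Na2SO3 (aq.)
Reagents that add atoms: osmium tetroxide, O=[Os](=O)(=O)=O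
Why: Hydrogen-bond-directed dihydroxylation: the OsO4–diamine complex is guided by the free 9-OH to the convex face, which is also anti to the 6-silyloxy group, setting C7 and C8 cis to the 9-OH.

**Step 27**
Reactants: 34 C7,C8,C9 all-cis triol
Product: 35 C7,C8 acetonide C9 carbinol C16 mesylate (fragmentation precursor)
Conditions: Me2C(OMe)2, PPTS, CH2Cl2, rt
Reagents that add atoms: 2,2-dimethoxypropane, COC(C)(C)OC
Why: Acid-catalysed transketalisation forms the dioxolane across the less hindered secondary/tertiary cis-diol and leaves the 9-OH free.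

**Step 28**
Reactants: 35 C7,C8 acetonide C9 carbinol C16 mesylate
Product: 36 ten-membered C9 ketone with C5=C16 methylene
Conditions: KOtBu (1.1 equiv), THF, 0 °C
Reagents that add atoms: none
Why: KOtBu deprotonates the free tertiary 9-OH, and the alkoxide forms C9=O as the C5–C9 σ bond becomes the C5=C16 π bond and mesylate leaves from C16 in a concerted push–pull process. The closest known type is the Grob (Wharton) fragmentation of cyclic 1,3-diol monosulfonates to medium-ring ketones. No ring is closed: the ten-membered ring C1–C10 appears when the bond shared by the cyclopentane and the cycloheptane is cut. No stereocentre is made, C5 and C9 become trigonal and the exocyclic alkene has no geometry, while C6, C7 and C8 were set beforehand on the rigid bicycle. The step needs fragmentation to outrun ester enolisation, retro-aldol cleavage and displacement, which is secured by the leaving group on a freely rotating CH2 that can always lie antiperiplanar to C5–C9, by one equivalent of base, by the C11 ketal, by the blocked C6 and C8 oxygens and by the neopentyl nature of the mesylate.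

**Step 29**
Reactants: 36 ten-membered C9 ketone
Product: 37 C9,C19 diol (9S)
Conditions: LiAlH4, THF, −78 to 0 °C
Reagents that add atoms: none
Why: Hydride should add to the C9 carbonyl from the ring periphery, anti to the C7–C8 ring bond, in the conformer with C=O opposed to the C8–O dipole and the branched C17 chain turned outward, giving the 9S carbinol, and the same reagent reduces the ester so that no lactone can close on the 9-oxygen.

**Step 30**
Reactants: 37 C9,C19 diol
Product: 38 C9,C19 bis(tert-butyldimethylsilyl) ether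
Conditions: TBSOTf, 2,6-lutidine, CH2Cl2, 0 °C
Reagents that add atoms: tert-butyldimethylsilyl trifluoromethanesulfonate, CC(C)(C)[Si](C)(C)OS(=O)(=O)C(F)(F)F
Why: Double silylation blocks the 9-OH as a hindered, acid-resistant ether and the primary alcohol as an acid-labile one.

**Step 31**
Reactants: 38 C9,C19 bis(tert-butyldimethylsilyl) ether
Product: 39 pentaol C11 ketone
Conditions: HCl (1 M aq.)/THF, rt
Reagents that add atoms: water, O
Why: Acid hydrolysis removes the triethylsilyl ethers, the primary silyl ether, the acetonide and the dioxolane in one operation, while the hindered C9 silyl ether and the triisopropylsilyl ether should survive.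

**Step 32**
Reactants: 39 pentaol C11 ketone
Product: 40 C7 γ-lactone (C17 epimers)
Conditions: TEMPO (cat.), PhI(OAc)2, CH2Cl2, rt
Reagents that add atoms: none
Why: Nitroxyl-catalysed oxidation is selective for the primary alcohol, and the aldehyde closes to the lactol with the 7-OH, the only γ-hydroxyl left free, and is oxidised on to the lactone.

**Step 33**
Reactants: 40 C7 γ-lactone
Product: 41 C11 spiro-epoxide (11S)
Conditions: Me3S(O)I, NaH, DMSO, rt
Reagents that add atoms: trimethylsulfoxonium iodide, C[S+](C)(C)=O.[I-]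
Why: Corey–Chaykovsky epoxidation: the sulfoxonium ylide adds reversibly and delivers CH2 equatorially, anti to the axial C1 methyl, giving the epoxide with axial oxygen, and this weakly basic ylide does not deprotonate the free hydroxyls.

**Step 34**
Reactants: 41 C11 spiro-epoxide
Product: 42 17R lactone
Conditions: DBU, toluene, 60 °C
Reagents that add atoms: none
Why: Base-mediated enolisation should equilibrate the lactone α-centre to the more stable epimer, with the methyl trans to the bulky C9 substituent and cis to the 8-OH.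

**Step 35**
Reactants: 42 17R lactone
Product: 43 tetraol with free 6-OH and 9-OH
Conditions: TBAF, THF, 40 °C; NH4Cl (aq.)
Reagents that add atoms: none
Why: Fluoride cleaves both remaining silyl ethers without touching epoxide or lactone.

**Step 36**
Reactants: 43 tetraol
Product: 44 C6 chloride (6S)
Conditions: PPh3, hexachloroacetone, CH2Cl2, 0 °C
Reagents that add atoms: hexachloroacetone, ClC(Cl)(Cl)C(=O)C(Cl)(Cl)Cl
Why: Appel-type chlorination through the alkoxyphosphonium salt converts the allylic alcohol to the chloride by SN2 with inversion, the hindered saturated alcohols reacting far more slowly and this reagent pair favouring direct over allylic substitution.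

**Step 37**
Reactants: 44 C6 chloride
Product: 45 CNP0104093.2
Conditions: Ac2O, pyridine, DMAP, rt
Reagents that add atoms: acetic anhydride, CC(=O)OC(C)=O
Why: Nucleophile-catalysed acylation esterifies the three secondary alcohols at C2, C9 and C14 and leaves the tertiary 8-OH free.

**Compound list**
1 | 2-methylcyclohexane-1,3-dione | CC1C(=O)CCCC1=O | starting material
2 | allyl bromide | C=CCBr | starting material
3 | 2-allyl-2-methylcyclohexane-1,3-dione | C=CCC1(C)C(=O)CCCC1=O | intermediate
4 | (2S,3S)-2-allyl-3-hydroxy-2-methylcyclohexan-1-one | C=CC[C@@]1(C)[C@@H](O)CCCC1=O | intermediate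
5 | C14 triethylsilyl ether of 4 | C=CC[C@@]1(C)[C@@H](O[Si](CC)(CC)CC)CCCC1=O | intermediate
6 | (E)-prop-1-enyl ketone | C/C=C/[C@@]1(C)[C@@H](O[Si](CC)(CC)CC)CCCC1=O | intermediate
7 | C10 enol triflate (C10=C11) | C/C=C/[C@@]1(C)[C@@H](O[Si](CC)(CC)CC)CCC=C1OS(=O)(=O)C(F)(F)F | intermediate
8 | ring A aldehyde (C2 formyl on C1) | O=C[C@@]1(C)[C@@H](O[Si](CC)(CC)CC)CCC=C1OS(=O)(=O)C(F)(F)F | intermediate
9 | C2 vinyl carbinol (both C2 epimers) | C=CC(O)[C@@]1(C)[C@@H](O[Si](CC)(CC)CC)CCC=C1OS(=O)(=O)C(F)(F)F | intermediate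
10 | ring A vinyl ketone | C=CC(=O)[C@@]1(C)[C@@H](O[Si](CC)(CC)CC)CCC=C1OS(=O)(=O)C(F)(F)F | intermediate
11 | methyl 2-oxocyclopentane-1-carboxylate | COC(=O)C1CCCC1=O | starting material
12 | Michael adduct (5S quaternary keto ester, C2 ketone) | COC(=O)[C@]1(CCC(=O)[C@@]2(C)[C@@H](O[Si](CC)(CC)CC)CCC=C2OS(=O)(=O)C(F)(F)F)CCCC1=O | intermediate
13 | C14 alcohol | COC(=O)[C@]1(CCC(=O)[C@@]2(C)[C@@H](O)CCC=C2OS(=O)(=O)C(F)(F)F)CCCC1=O | intermediate
14 | anti-1,3-diol (2S,14S) | COC(=O)[C@]1(CC[C@H](O)[C@@]2(C)[C@@H](O)CCC=C2OS(=O)(=O)C(F)(F)F)CCCC1=O | intermediate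
15 | C2,C14 bis(triethylsilyl) ether | COC(=O)[C@]1(CC[C@H](O[Si](CC)(CC)CC)[C@@]2(C)[C@@H](O[Si](CC)(CC)CC)CCC=C2OS(=O)(=O)C(F)(F)F)CCCC1=O | intermediate
16 | cyclohexene keto ester (C10=C11) | COC(=O)[C@]1(CC[C@H](O[Si](CC)(CC)CC)[C@@]2(C)[C@@H](O[Si](CC)(CC)CC)CCC=C2)CCCC1=O | intermediate
17 | C9 trimethylsilyl enol ether (not isolated) | COC(=O)[C@]1(CC[C@H](O[Si](CC)(CC)CC)[C@@]2(C)[C@@H](O[Si](CC)(CC)CC)CCC=C2)CCC=C1O[Si](C)(C)C | intermediate
18 | ring C cyclopentenone (C9 ketone, C7=C8) | COC(=O)[C@]1(CC[C@H](O[Si](CC)(CC)CC)[C@@]2(C)[C@@H](O[Si](CC)(CC)CC)CCC=C2)CC=CC1=O | intermediate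
19 | trans-bromohydrin (C10 Br, C11 OH) | COC(=O)[C@]1(CC[C@H](O[Si](CC)(CC)CC)[C@@]2(C)[C@@H](O[Si](CC)(CC)CC)CC[C@H](O)[C@H]2Br)CC=CC1=O | intermediate
20 | α-bromo ketone (C10 Br, C11 ketone) | COC(=O)[C@]1(CC[C@H](O[Si](CC)(CC)CC)[C@@]2(C)[C@@H](O[Si](CC)(CC)CC)CCC(=O)[C@H]2Br)CC=CC1=O | intermediate
21 | tricyclic ketol (rings B/C cis-fused, 9-OH cis to ester, A/B trans) | COC(=O)[C@]14CC[C@H](O[Si](CC)(CC)CC)[C@@]2(C)[C@@H](O[Si](CC)(CC)CC)CCC(=O)[C@@H]2[C@]4(O)C=CC1 | intermediate
22 | C9 trimethylsilyl ether C11 ketone (not isolated) | COC(=O)[C@]14CC[C@H](O[Si](CC)(CC)CC)[C@@]2(C)[C@@H](O[Si](CC)(CC)CC)CCC(=O)[C@@H]2[C@]4(O[Si](C)(C)C)C=CC1 | intermediate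
23 | C11 dioxolane C9 trimethylsilyl ether | COC(=O)[C@]14CC[C@H](O[Si](CC)(CC)CC)[C@@]2(C)[C@@H](O[Si](CC)(CC)CC)CCC3(OCCO3)[C@@H]2[C@]4(O[Si](C)(C)C)C=CC1 | intermediate
24 | C16 primary alcohol | OC[C@]14CC[C@H](O[Si](CC)(CC)CC)[C@@]2(C)[C@@H](O[Si](CC)(CC)CC)CCC3(OCCO3)[C@@H]2[C@]4(O[Si](C)(C)C)C=CC1 | intermediate
25 | C16 mesylate | CS(=O)(=O)OC[C@]14CC[C@H](O[Si](CC)(CC)CC)[C@@]2(C)[C@@H](O[Si](CC)(CC)CC)CCC3(OCCO3)[C@@H]2[C@]4(O[Si](C)(C)C)C=CC1 | intermediate
26 | C6 enone (C6 ketone, C7=C8) | CS(=O)(=O)OC[C@]14CC[C@H](O[Si](CC)(CC)CC)[C@@]2(C)[C@@H](O[Si](CC)(CC)CC)CCC3(OCCO3)[C@@H]2[C@]4(O[Si](C)(C)C)C=CC1=O | intermediate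
27 | methyl propanoate | CCC(=O)OC | starting material
28 | (E)-1-methoxy-1-(trimethylsilyloxy)prop-1-ene | C/C=C(\OC)O[Si](C)(C)C | intermediate
29 | C6 silyl enol ether Michael adduct (not isolated; C8, C17 epimers) | CS(=O)(=O)OC[C@]14CC[C@H](O[Si](CC)(CC)CC)[C@@]2(C)[C@@H](O[Si](CC)(CC)CC)CCC3(OCCO3)[C@@H]2[C@]4(O[Si](C)(C)C)C(C(C)C(=O)OC)C=C1O[Si](C)(C)C | intermediate
30 | C8-substituted enone (C17 epimers) | CS(=O)(=O)OC[C@]14CC[C@H](O[Si](CC)(CC)CC)[C@@]2(C)[C@@H](O[Si](CC)(CC)CC)CCC3(OCCO3)[C@@H]2[C@]4(O[Si](C)(C)C)C(C(C)C(=O)OC)=CC1=O | intermediate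
31 | C9 hydroxy enone (not isolated; C17 epimers) | CS(=O)(=O)OC[C@]14CC[C@H](O[Si](CC)(CC)CC)[C@@]2(C)[C@@H](O[Si](CC)(CC)CC)CCC3(OCCO3)[C@@H]2[C@]4(O)C(C(C)C(=O)OC)=CC1=O | intermediate
32 | C6,C9 diol, 6-OH trans to 9-OH (C17 epimers) | CS(=O)(=O)OC[C@]14CC[C@H](O[Si](CC)(CC)CC)[C@@]2(C)[C@@H](O[Si](CC)(CC)CC)CCC3(OCCO3)[C@@H]2[C@]4(O)C(C(C)C(=O)OC)=C[C@@H]1O | intermediate
33 | C6 triisopropylsilyl ether (C17 epimers) | CS(=O)(=O)OC[C@]14CC[C@H](O[Si](CC)(CC)CC)[C@@]2(C)[C@@H](O[Si](CC)(CC)CC)CCC3(OCCO3)[C@@H]2[C@]4(O)C(C(C)C(=O)OC)=C[C@@H]1O[Si](C(C)C)(C(C)C)C(C)C | intermediate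
34 | C7,C8,C9 all-cis triol (C17 epimers) | CS(=O)(=O)OC[C@]14CC[C@H](O[Si](CC)(CC)CC)[C@@]2(C)[C@@H](O[Si](CC)(CC)CC)CCC3(OCCO3)[C@@H]2[C@]4(O)[C@@](C(C)C(=O)OC)(O)[C@@H](O)[C@@H]1O[Si](C(C)C)(C(C)C)C(C)C | intermediate
35 | fragmentation precursor: C7,C8 acetonide, C9 carbinol, C16 mesylate (C17 epimers) | CS(=O)(=O)OC[C@]14CC[C@H](O[Si](CC)(CC)CC)[C@@]2(C)[C@@H](O[Si](CC)(CC)CC)CCC3(OCCO3)[C@@H]2[C@]4(O)[C@@]5(C(C)C(=O)OC)OC(C)(C)O[C@H]5[C@@H]1O[Si](C(C)C)(C(C)C)C(C)C | intermediate
36 | fragmentation product: ten-membered C9 ketone, C5=C16 methylene (C17 epimers) | C=C1CC[C@H](O[Si](CC)(CC)CC)[C@@]2(C)[C@@H](O[Si](CC)(CC)CC)CCC3(OCCO3)[C@@H]2C(=O)[C@@]4(C(C)C(=O)OC)OC(C)(C)O[C@H]4[C@@H]1O[Si](C(C)C)(C(C)C)C(C)C | intermediate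
37 | C9,C19 diol, 9S (C17 epimers) | C=C1CC[C@H](O[Si](CC)(CC)CC)[C@@]2(C)[C@@H](O[Si](CC)(CC)CC)CCC3(OCCO3)[C@@H]2[C@H](O)[C@@]4(C(C)CO)OC(C)(C)O[C@H]4[C@@H]1O[Si](C(C)C)(C(C)C)C(C)C | intermediate
38 | C9,C19 bis(tert-butyldimethylsilyl) ether (C17 epimers) | C=C1CC[C@H](O[Si](CC)(CC)CC)[C@@]2(C)[C@@H](O[Si](CC)(CC)CC)CCC3(OCCO3)[C@@H]2[C@H](O[Si](C)(C)C(C)(C)C)[C@@]4(C(C)CO[Si](C)(C)C(C)(C)C)OC(C)(C)O[C@H]4[C@@H]1O[Si](C(C)C)(C(C)C)C(C)C | intermediate
39 | pentaol C11 ketone, C9 OTBS, C6 OTIPS (C17 epimers) | C=C1CC[C@H](O)[C@@]2(C)[C@@H](O)CCC(=O)[C@@H]2[C@H](O[Si](C)(C)C(C)(C)C)[C@](O)(C(C)CO)[C@@H](O)[C@@H]1O[Si](C(C)C)(C(C)C)C(C)C | intermediate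
40 | C7 γ-lactone C11 ketone (C17 epimers) | C=C1CC[C@H](O)[C@@]2(C)[C@@H](O)CCC(=O)[C@@H]2[C@H](O[Si](C)(C)C(C)(C)C)[C@]2(O)C(C)C(=O)O[C@H]2[C@@H]1O[Si](C(C)C)(C(C)C)C(C)C | intermediate
41 | C11 spiro-epoxide, 11S (C17 epimers) | C=C1CC[C@H](O)[C@@]2(C)[C@@H](O)CC[C@@]3(CO3)[C@@H]2[C@H](O[Si](C)(C)C(C)(C)C)[C@]2(O)C(C)C(=O)O[C@H]2[C@@H]1O[Si](C(C)C)(C(C)C)C(C)C | intermediate
42 | 17R lactone | C=C1CC[C@H](O)[C@@]2(C)[C@@H](O)CC[C@@]3(CO3)[C@@H]2[C@H](O[Si](C)(C)C(C)(C)C)[C@]2(O)[C@@H](C)C(=O)O[C@H]2[C@@H]1O[Si](C(C)C)(C(C)C)C(C)C | intermediate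
43 | tetraol (free OH at C2, C6, C9, C14; 8-OH) | C=C1CC[C@H](O)[C@@]2(C)[C@@H](O)CC[C@@]3(CO3)[C@@H]2[C@H](O)[C@]2(O)[C@@H](C)C(=O)O[C@H]2[C@@H]1O | intermediate
44 | C6 chloride, 6S | C=C1CC[C@H](O)[C@@]2(C)[C@@H](O)CC[C@@]3(CO3)[C@@H]2[C@H](O)[C@]2(O)[C@@H](C)C(=O)O[C@H]2[C@H]1Cl | intermediate
45 | CNP0104093.2 | C=C1CC[C@H](OC(C)=O)[C@@]2(C)[C@@H](OC(C)=O)CC[C@@]3(CO3)[C@@H]2[C@H](OC(C)=O)[C@]2(O)[C@@H](C)C(=O)O[C@H]2[C@H]1Cl | target

**Step count and risks**
Total steps: 37. Longest linear sequence: 36 (steps 1–21 and 23–37; step 22 prepares the ketene acetal).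

Steps most likely to fail:

Step 28 (key fragmentation). What may go wrong: deprotonation α to the C19 ester followed by β-elimination of the C8 dioxolane oxygen, or attack of the C9 alkoxide on the ester, may compete with bond scission. Fallback: from 35 the ester is reduced first (DIBAL-H, CH2Cl2, −78 °C, mesylate untouched) to the primary alcohol F2, which is silylated (TBSCl, imidazole) to the silyl ether F3 and fragmented with KOtBu to the ester-free ketone F4. LiAlH4 then gives the 9S alcohol F5, and TBSOTf/2,6-lutidine returns to the route at 38.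

Step 17 (ring B closure). What may go wrong: the samarium enolate may be protonated, or the hindered aldol may revert, before the seven-membered ring forms, so that reduction occurs without C–C bond formation. Fallback: from 20, zinc dust and TMSCl (Et2O, 0 °C) should give regiospecifically the C10=C11 trimethylsilyl enol ether F1. A Lewis-acid Mukaiyama aldol (TiCl4, CH2Cl2, −78 °C) onto the C9 carbonyl then closes ring B irreversibly and returns to the route at 21.

Step 29 (C9 reduction). What may go wrong: poor facial selectivity at the macrocyclic carbonyl, giving the 9-epimer. Fallback: from 36 a reagent-controlled Corey–Bakshi–Shibata reduction (matched enantiomer of the B-methyl oxazaborolidine, catecholborane, toluene, −78 °C) overrides the substrate bias and gives the 9S hydroxy ester F6 (or its C9 lactone). LiAlH4 then reduces the ester or lactone and returns to the route at 37.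

**Further compounds**
F1 | step 17 | C10=C11 trimethylsilyl enol ether of ring A | COC(=O)[C@]1(CC[C@H](O[Si](CC)(CC)CC)[C@@]2(C)[C@@H](O[Si](CC)(CC)CC)CCC(O[Si](C)(C)C)=C2)CC=CC1=O
F2 | step 28 | C19 primary alcohol of the tricyclic mesylate | CS(=O)(=O)OC[C@]14CC[C@H](O[Si](CC)(CC)CC)[C@@]2(C)[C@@H](O[Si](CC)(CC)CC)CCC3(OCCO3)[C@@H]2[C@]4(O)[C@@]5(C(C)CO)OC(C)(C)O[C@H]5[C@@H]1O[Si](C(C)C)(C(C)C)C(C)C
F3 | step 28 | C19 tert-butyldimethylsilyl ether of F2 | CS(=O)(=O)OC[C@]14CC[C@H](O[Si](CC)(CC)CC)[C@@]2(C)[C@@H](O[Si](CC)(CC)CC)CCC3(OCCO3)[C@@H]2[C@]4(O)[C@@]5(C(C)CO[Si](C)(C)C(C)(C)C)OC(C)(C)O[C@H]5[C@@H]1O[Si](C(C)C)(C(C)C)C(C)C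
F4 | step 28 | ester-free ten-membered C9 ketone | C=C1CC[C@H](O[Si](CC)(CC)CC)[C@@]2(C)[C@@H](O[Si](CC)(CC)CC)CCC3(OCCO3)[C@@H]2C(=O)[C@@]4(C(C)CO[Si](C)(C)C(C)(C)C)OC(C)(C)O[C@H]4[C@@H]1O[Si](C(C)C)(C(C)C)C(C)C
F5 | step 28 | 9S alcohol with C19 silyl ether | C=C1CC[C@H](O[Si](CC)(CC)CC)[C@@]2(C)[C@@H](O[Si](CC)(CC)CC)CCC3(OCCO3)[C@@H]2[C@H](O)[C@@]4(C(C)CO[Si](C)(C)C(C)(C)C)OC(C)(C)O[C@H]4[C@@H]1O[Si](C(C)C)(C(C)C)C(C)C
F6 | step 29 | 9S hydroxy ester | C=C1CC[C@H](O[Si](CC)(CC)CC)[C@@]2(C)[C@@H](O[Si](CC)(CC)CC)CCC3(OCCO3)[C@@H]2[C@H](O)[C@@]4(C(C)C(=O)OC)OC(C)(C)O[C@H]4[C@@H]1O[Si](C(C)C)(C(C)C)C(C)C
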